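The 1,2-dioxane is read as the cyclic methyl peroxyketal of a γ-hydroperoxy ketone: ring carbon C6, which carries OMe, O1 and the side chain, is a masked ketone, and the peroxide oxygen O2 on C3 is its internal nucleophile. The bond from C6 to the first side-chain methylene is therefore made as an acyl–alkyl bond. The key step, a palladium-catalysed thioester–alkylzinc (Fukuyama) coupling, joins the complete C16 dienyne chain to an open-chain C1–C6 thioester that already holds the C3 peroxide stereocentre (from an organocatalytic enal peroxidation) and the carboxyl group. Acidic methanol then closes the ring onto C6 under anomeric control.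

Key step: step 9

Remark: ring atoms are numbered O1, O2, C3 (bearing CH2CO2H), C4, C5, C6 (bearing OMe and the side chain); hydroperoxide 14 is assumed not to be commercial and is made in step 6.

Step 1
Reactants: 1 (E)-1,2-dichloroethene; 2 5-chloropent-1-yne
Product: 3 (1E)-1,7-dichlorohept-1-en-3-yne
Conditions: Pd(PPh3)4 (5 mol%), CuI (10 mol%), n-BuNH2, Et2O, rt; 1 in excess (5 equiv)
Reagents that add atoms: none
Why: Sonogashira coupling (zerovalent palladium with CuI) of the terminal alkyne with excess (E)-1,2-dichloroethene should stop at mono-alkynylation and retains the E geometry, which becomes the E alkene of the side chain.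

Step 2
Reactants: 3 (1E)-1,7-dichlorohept-1-en-3-yne; 4 9-bromonon-1-ene
Product: 6 (10E)-16-chlorohexadeca-1,10-dien-12-yne, via non-8-enylmagnesium bromide 5 (not isolated)
Conditions: 4, Mg turnings, THF, rt; then 3, Fe(acac)3 (5 mol%), THF/NMP, 0 °C
Reagents that add atoms: none
Why: Iron-catalysed Kumada-type cross-coupling of an alkenyl chloride with a primary alkyl Grignard reagent is fast at 0 °C and proceeds with retention of alkene geometry, while the primary alkyl chloride should stay untouched.

Step 3
Reactants: 6 (10E)-16-chlorohexadeca-1,10-dien-12-yne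
Product: 7 (10E)-16-iodohexadeca-1,10-dien-12-yne
Conditions: NaI (5 equiv), acetone, reflux
Reagents that add atoms: sodium iodide, [Na+].[I-]
Why: Finkelstein halide exchange (SN2) at the primary chloride, driven by precipitation of NaCl in acetone, gives the iodide needed for zinc insertion.

Step 4
Reactants: 8 pent-4-enoyl chloride; 9 ethanethiol
Product: 10 S-ethyl pent-4-enethioate
Conditions: Et3N, CH2Cl2, 0 °C to rt
Reagents that add atoms: none
Why: Nucleophilic acyl substitution of the acid chloride by the thiol gives the thioester that later serves as the acyl donor.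

Step 5
Reactants: 10 S-ethyl pent-4-enethioate; 11 (2E)-but-2-enal
Product: 12 S-ethyl (4E)-6-oxohex-4-enethioate
Conditions: second-generation Hoveyda–Grubbs catalyst RuCl2(H2IMes)(=CH-C6H4-2-OiPr) (3 mol%), 11 (5 equiv), CH2Cl2, 40 °C
Reagents that add atoms: none
Why: Olefin cross-metathesis of a terminal alkene with excess crotonaldehyde should give the E enal as the thermodynamic product, and the S-alkyl thioester does not bind the ruthenium carbene strongly.

Step 6
Reactants: 13 2,3-dimethylbut-2-ene
Product: 14 2-hydroperoxy-2-methoxypropane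
Conditions: O3, MeOH/CH2Cl2, −78 °C; N2 purge; kept as a cold concentrated solution
Reagents that add atoms: ozone, [O-][O+]=O; methanol, CO
Why: Ozonolysis in methanol: the primary ozonide cleaves (Criegee mechanism) to acetone and acetone O-oxide, which methanol traps as the α-methoxy hydroperoxide.

Step 7
Reactants: 12 S-ethyl (4E)-6-oxohex-4-enethioate; 14 2-hydroperoxy-2-methoxypropane
Product: 15 S-ethyl (4S)-4-[(2-methoxypropan-2-yl)peroxy]-6-oxohexanethioate
Conditions: (R)-α,α-diphenylprolinol trimethylsilyl ether (10 mol%), PhCO2H (10 mol%), toluene, 0 °C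
Reagents that add atoms: none
Why: Iminium-ion organocatalysis (asymmetric oxa-Michael addition, here an enal β-peroxidation): the E-iminium ion of 12 is shielded on one face by the CPh2(OSiMe3) group, so the hydroperoxide adds anti to it, which for the R catalyst is the Si face of C4 and should set the 4S centre (C3 of the target), while benzoic acid speeds protonation of the enamine over its collapse to an epoxide.

Step 8
Reactants: 15 S-ethyl (4S)-4-[(2-methoxypropan-2-yl)peroxy]-6-oxohexanethioate
Product: 16 (3S)-6-(ethylsulfanyl)-3-[(2-methoxypropan-2-yl)peroxy]-6-oxohexanoic acid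
Conditions: NaClO2, NaH2PO4, 2-methylbut-2-ene, t-BuOH/H2O, 0 °C, short reaction time; used directly
Reagents that add atoms: sodium chlorite, [Na+].[O-]Cl=O
Why: Pinnick oxidation converts the aldehyde into the acid under cold, buffered conditions that should leave the thioester, the acid-labile peroxyketal and the C3 centre untouched, and 2-methylbut-2-ene removes the hypochlorite formed.

Step 9
Reactants: 7 (10E)-16-iodohexadeca-1,10-dien-12-yne; 16 (3S)-6-(ethylsulfanyl)-3-[(2-methoxypropan-2-yl)peroxy]-6-oxohexanoic acid
Product: 20 (3S,12E)-3-[(2-methoxypropan-2-yl)peroxy]-6-oxodocosa-12,21-dien-10-ynoic acid, via alkylzinc iodide 17 (not isolated), via trimethylsilyl ester 18 (not isolated), via coupled silyl ester 19 (not isolated)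
Conditions: 7, Zn dust, LiCl, THF, 40 °C; separately 16, MeC(OSiMe3)=NSiMe3 (BSA), THF, rt; then both solutions, PdCl2(PPh3)2 (5 mol%), toluene/THF, rt; aq. NH4Cl work-up
Reagents that add atoms: none
Why: Zerovalent palladium inserts into the C(acyl)–S bond of the thioester, the primary alkylzinc iodide transmetallates, and reductive elimination forms the ketone bond between C6 and the first side-chain methylene; this is the Fukuyama thioester–organozinc ketone synthesis. No ring is closed in this step; the product is the open-chain γ-peroxy ketone from which the dioxane forms in step 10. No stereocentre is created, and C3 with its peroxide should be carried through unchanged because the conditions are neutral and neither oxidise nor reduce a dialkyl peroxyketal. The selectivity needed is chemoselectivity for the thioester over the silyl ester, the O–O bond, the enyne and the terminal alkene; it is secured by the low nucleophilicity of RZnI and by oxidative addition being specific to the C–S bond. Transient silylation of the acid with BSA removes the only acidic proton, so the organozinc is not protonated, and the silyl ester is lost again on aqueous work-up.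

Step 10
Reactants: 20 (3S,12E)-3-[(2-methoxypropan-2-yl)peroxy]-6-oxodocosa-12,21-dien-10-ynoic acid
Product: 23 2-[(3S,6R)-6-[(6E)-hexadeca-6,15-dien-4-yn-1-yl]-6-methoxy-1,2-dioxan-3-yl]acetic acid, via free hydroperoxide 21 (not isolated), via peroxy hemiketal 22 (not isolated)
Conditions: MeOH (20 equiv), camphorsulfonic acid (10 mol%), CH2Cl2, 0 °C to rt
Reagents that add atoms: methanol, CO
Why: Acid-catalysed transketalisation: methanolysis removes the 2-methoxypropan-2-yl group, the freed C3 hydroperoxide adds to the C6 ketone (6-exo-trig hemiketalisation) and the hemiketal exchanges OH for OMe through the peroxycarbenium ion, all reversibly, so C6 should settle under thermodynamic control with OMe axial (anomeric effect) and both carbon substituents equatorial, which for 3S is the 6R configuration of the target.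

Compound list
1 | (E)-1,2-dichloroethene | Cl/C=C/Cl | starting material
2 | 5-chloropent-1-yne | C#CCCCCl | starting material
3 | (1E)-1,7-dichlorohept-1-en-3-yne | Cl/C=C/C#CCCCCl | intermediate
4 | 9-bromonon-1-ene | C=CCCCCCCCBr | starting material
5 | non-8-en-1-ylmagnesium bromide | C=CCCCCCCC[Mg]Br | intermediate
6 | (10E)-16-chlorohexadeca-1,10-dien-12-yne | C=CCCCCCCC/C=C/C#CCCCCl | intermediate
7 | (10E)-16-iodohexadeca-1,10-dien-12-yne | C=CCCCCCCC/C=C/C#CCCCI | intermediate
8 | pent-4-enoyl chloride | C=CCCC(=O)Cl | starting material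
9 | ethanethiol | CCS | starting material
10 | S-ethyl pent-4-enethioate | C=CCCC(=O)SCC | intermediate
11 | (2E)-but-2-enal | C/C=C/C=O | starting material
12 | S-ethyl (4E)-6-oxohex-4-enethioate | O=C/C=C/CCC(=O)SCC | intermediate
13 | 2,3-dimethylbut-2-ene | CC(C)=C(C)C | starting material
14 | 2-hydroperoxy-2-methoxypropane | COC(C)(C)OO | intermediate
15 | S-ethyl (4S)-4-[(2-methoxypropan-2-yl)peroxy]-6-oxohexanethioate | CCSC(=O)CC[C@@H](CC=O)OOC(C)(C)OC | intermediate
16 | (3S)-6-(ethylsulfanyl)-3-[(2-methoxypropan-2-yl)peroxy]-6-oxohexanoic acid | CCSC(=O)CC[C@@H](CC(=O)O)OOC(C)(C)OC | intermediate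
17 | [(6E)-hexadeca-6,15-dien-4-yn-1-yl](iodo)zinc | C=CCCCCCCC/C=C/C#CCCC[Zn]I | intermediate
18 | trimethylsilyl (3S)-6-(ethylsulfanyl)-3-[(2-methoxypropan-2-yl)peroxy]-6-oxohexanoate | CCSC(=O)CC[C@@H](CC(=O)O[Si](C)(C)C)OOC(C)(C)OC | intermediate
19 | trimethylsilyl (3S,12E)-3-[(2-methoxypropan-2-yl)peroxy]-6-oxodocosa-12,21-dien-10-ynoate | C=CCCCCCCC/C=C/C#CCCCC(=O)CC[C@@H](CC(=O)O[Si](C)(C)C)OOC(C)(C)OC | intermediate
20 | (3S,12E)-3-[(2-methoxypropan-2-yl)peroxy]-6-oxodocosa-12,21-dien-10-ynoic acid | C=CCCCCCCC/C=C/C#CCCCC(=O)CC[C@@H](CC(=O)O)OOC(C)(C)OC | intermediate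
21 | (3S,12E)-3-hydroperoxy-6-oxodocosa-12,21-dien-10-ynoic acid | C=CCCCCCCC/C=C/C#CCCCC(=O)CC[C@@H](CC(=O)O)OO | intermediate
22 | 2-[(3S)-6-[(6E)-hexadeca-6,15-dien-4-yn-1-yl]-6-hydroxy-1,2-dioxan-3-yl]acetic acid (both C6 epimers) | C=CCCCCCCC/C=C/C#CCCCC1(O)CC[C@@H](CC(=O)O)OO1 | intermediate
23 | 2-[(3S,6R)-6-[(6E)-hexadeca-6,15-dien-4-yn-1-yl]-6-methoxy-1,2-dioxan-3-yl]acetic acid | C=CCCCCCCC/C=C/C#CCCC[C@]1(OC)CC[C@@H](CC(=O)O)OO1 | target

Total step count: 10. Longest linear sequence: 6 steps (steps 4, 5, 7, 8, 9, 10).

Steps most likely to fail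

Step 7 (enantioselective peroxidation). The β-peroxy enamine may close onto its own O–O bond, giving an epoxide with loss of the peroxide, or the addition may show poor facial selectivity. Fallback: the C3–O bond is made by stereospecific SN2 displacement instead of conjugate addition; it sets out from hydroperoxide 14 and returns to the route at aldehyde 15. Commercial 4-[(tert-butyldimethylsilyl)oxy]butanal is allylated with B-allyldiisopinocampheylborane (the antipode that delivers the R alcohol; Et2O, −78 °C, then NaOH/H2O2) to give (4R)-7-[(tert-butyldimethylsilyl)oxy]hept-1-en-4-ol F1. 4-Nitrobenzenesulfonyl chloride, pyridine and DMAP convert it into (4R)-7-[(tert-butyldimethylsilyl)oxy]hept-1-en-4-yl 4-nitrobenzenesulfonate F2. Displacement with 14 (CsOH·H2O, DMF, 0 °C) should proceed with inversion to tert-butyl({(4S)-4-[(2-methoxypropan-2-yl)peroxy]hept-6-en-1-yl}oxy)dimethylsilane F3. Bu4NF gives (4S)-4-[(2-methoxypropan-2-yl)peroxy]hept-6-en-1-ol F4, buffered TEMPO/PhI(OAc)2 oxidation in MeCN/H2O gives (4S)-4-[(2-methoxypropan-2-yl)peroxy]hept-6-enoic acid F5, and EtSH/DCC/DMAP gives S-ethyl (4S)-4-[(2-methoxypropan-2-yl)peroxy]hept-6-enethioate F6. Ozonolysis of the terminal alkene (O3, CH2Cl2, −78 °C; PPh3) then delivers 15.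

Step 9 (key coupling). The O–O bond may be cleaved by the organozinc reagent or by low-valent palladium, or the organozinc may be protonated if silylation is incomplete. Fallback: the fragment union is moved ahead of the peroxide; it sets out from iodide 7 and enal 12 and returns at keto acid 20. The zinc reagent 17 made from 7 is coupled under the same palladium catalysis with 12, which carries neither peroxide nor acid, to give (2E,12E)-6-oxodocosa-2,12,21-trien-10-ynal F7. Amine-catalysed addition of 14 as in step 7 gives (3S,12E)-3-[(2-methoxypropan-2-yl)peroxy]-6-oxodocosa-12,21-dien-10-ynal F8, and chlorite oxidation as in step 8 gives 20.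

Step 10 (ring closure). Partial Fischer esterification of the acid and incomplete equilibration at C6 may give mixtures. Fallback: esterification is made deliberate; it sets out from 20 and returns at 23. HCl in MeOH (from AcCl, rt) drives deprotection, ring closure, equilibration and esterification to methyl 2-[(3S,6R)-6-[(6E)-hexadeca-6,15-dien-4-yn-1-yl]-6-methoxy-1,2-dioxan-3-yl]acetate F9, which is purified and then saponified (LiOH, THF/H2O, 0 °C) to 23.

Further compounds
F1 | step 7 | (4R)-7-[(tert-butyldimethylsilyl)oxy]hept-1-en-4-ol | CC(C)(C)[Si](C)(C)OCCC[C@H](CC=C)O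
F2 | step 7 | (4R)-7-[(tert-butyldimethylsilyl)oxy]hept-1-en-4-yl 4-nitrobenzenesulfonate | CC(C)(C)[Si](C)(C)OCCC[C@H](CC=C)OS(=O)(=O)c1ccc(cc1)[N+](=O)[O-]
F3 | step 7 | tert-butyl({(4S)-4-[(2-methoxypropan-2-yl)peroxy]hept-6-en-1-yl}oxy)dimethylsilane | CC(C)(C)[Si](C)(C)OCCC[C@@H](CC=C)OOC(C)(C)OC
F4 | step 7 | (4S)-4-[(2-methoxypropan-2-yl)peroxy]hept-6-en-1-ol | OCCC[C@@H](CC=C)OOC(C)(C)OC
F5 | step 7 | (4S)-4-[(2-methoxypropan-2-yl)peroxy]hept-6-enoic acid | OC(=O)CC[C@@H](CC=C)OOC(C)(C)OC
F6 | step 7 | S-ethyl (4S)-4-[(2-methoxypropan-2-yl)peroxy]hept-6-enethioate | CCSC(=O)CC[C@@H](CC=C)OOC(C)(C)OC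
F7 | step 9 | (2E,12E)-6-oxodocosa-2,12,21-trien-10-ynal | C=CCCCCCCC/C=C/C#CCCCC(=O)CC/C=C/C=O
F8 | step 9 | (3S,12E)-3-[(2-methoxypropan-2-yl)peroxy]-6-oxodocosa-12,21-dien-10-ynal | C=CCCCCCCC/C=C/C#CCCCC(=O)CC[C@@H](CC=O)OOC(C)(C)OC
F9 | step 10 | methyl 2-[(3S,6R)-6-[(6E)-hexadeca-6,15-dien-4-yn-1-yl]-6-methoxy-1,2-dioxan-3-yl]acetate | C=CCCCCCCC/C=C/C#CCCC[C@]1(OC)CC[C@@H](CC(=O)OC)OO1
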